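Compound numbers are those of the steps and of the compound list below.

## Analysis of the target

The target 17 is a 2,3-dihydro-1,4-benzodioxine: aromatic ring A is fused to a dioxane ring through O1 (on C8a) and O4 (on C4a). C2 carries a hydroxymethyl group, C3 the 3,4-dihydroxy-5-methoxyphenyl ring C, C6 an (E)-3-hydroxyprop-1-enyl chain and C8 a methoxy group. The only stereocentres are the neighbouring C2 (R) and C3 (S). Hydroxymethyl and aryl are cis, the less stable arrangement, so it has to be made under kinetic control. Sensitive groups are the free catechol (oxidation, chelation of metals), the electron-rich cinnamyl alcohol (ionises in acid) and the C3–O4 bond. That bond is a benzylic aryl ether para to a free phenol, which base can open through a quinone methide and reclose to the trans isomer. Ring A is unsymmetrical, so O1 (next to the methoxy-bearing C8) and O4 must be placed without regiochemical ambiguity; two successive SN2 closures from (E)-alkene-derived diols or epoxides would give trans. The strategy rests on O4: it lies between the aromatic carbon C4a and the benzylic, aryl-bearing C3, the pattern left when an aryl carbon moves from carbon to a peroxide oxygen. Taking O4 out joins C4a to C3 and turns the dioxane ring into the furan ring of a 3-aryl-2,3-dihydrobenzofuran.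

## Retrosynthetic reasoning

**17 to 16.** No skeletal bond is cut. The three hydroxyl groups are carried as acetates and the allylic alcohol as a methyl cinnamate, so that one hydride reduction at low temperature frees all four oxygen functions. Basic ester cleavage was ruled out: a phenoxide para to C3 at room temperature invites quinone methide opening of the C3–O4 bond and loss of the cis configuration.

**16 to 14 and 15.** The C6–vinyl bond is cut (Mizoroki–Heck). The alkene would not survive hydrogenation, autoxidation or Lewis acid, so it comes last; a chloride at C6 passes through all of these. The forward reaction must activate an electron-rich aryl chloride under conditions that leave the aryl acetates intact.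

**14 to 12, through 13.** This is the key disconnection. The O4–C4a and C3–H bonds are cut, C4a is rejoined to C3, and the oxygen becomes a hydroperoxide on C3.
- The oxygen that is hard to place on ring A is not brought in with ring A. It is inserted into an existing C–C bond, so ring A is simply phenol 6 with one oxygen, and the O1/O4 regiochemistry is automatic.
- C3 is stereochemically irrelevant in 12, so only C2 has to be controlled beforehand.
- The cis relation arises when hydride is delivered to cation 13.
- The forward step must make C4a migrate, break the O–O rather than the C3–O bond, reduce 13 before it loses the C2 proton, and deliver hydride anti to the C2 substituent.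

**12 to 11.** The C3–O bond is cut back to C3–H. That hydrogen is tertiary and benzylic to both rings, the weakest C–H bond in 11, so aerobic autoxidation should find it.

**11 to 10.** The two hydrogens at C2 and C3 are removed, giving a flat, achiral benzofuran. Asymmetric hydrogenation then has one job, the configuration at C2.

**10 to 9 to 8.** Functional group changes only. The ester at C2 is reduced to the hydroxymethyl group; the ring C acetates fall off in the same reduction and are put back together with the new primary acetate.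

**8 to 7.** The C3–C3a bond is cut (acid cyclodehydration of an aryloxy ketone). The ketone carbon becomes C3 and the only free position ortho to the ether oxygen of ring A becomes C3a.

**7 to 5 and 6.** The O1–C2 bond is cut (carbene O–H insertion). A neutral method is chosen because a phenoxide would transfer acetyl groups from ring C.

**5 to 4 to 2 and 3, and 2 to 1.** Diazo transfer, then the bond between the aldehyde carbon of 2 and the diazo carbon of 3 (Roskamp homologation), then acetylation of 1. The aldehyde carbon of 1 ends as C3 of the target.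

## Alternatives that were turned down

**Alternative 1:** oxonium ylide aldol.
- Disconnection: O1–C2 and C2–C3 in one step.
- Forward key step: under dirhodium catalysis with a chiral phosphoric acid, the carbene from 3 is taken up by phenol A2 (4-bromo-2-iodo-6-methoxyphenol). The oxonium ylide adds to aldehyde A3 (3,4-bis(silyloxy)-5-methoxybenzaldehyde) and gives the anti hydroxy ester A1. No ring closes; etherification at the iodide (retention), ester reduction and coupling at the bromide would follow.
- For: it is the most convergent plan, sets both stereocentres at once and is shorter on paper than the chosen route. On step economy it is stronger.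
- Against: ylide interception is established for aryl diazoacetates. With the acceptor-only carbene from 3 the 1,2-proton shift to the plain O–H insertion product is fast, and A2 is hindered on both sides. Both stereocentres then depend on one multicomponent event. The later aryl ether closure needs base and heat on an epimerisable aryloxy ester, and iodide has to be told from bromide.
- Comparison: the chosen strategy spreads the risk. C2 comes from a hydrogenation, C3 from substrate control, and the main failure path of its key step can be recycled.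

**Alternative 2:** diazodione–epoxide annulation.
- Disconnection: C8a–O1 and O4–C3, with ring A still a cyclohexanedione.
- Forward key step: the dirhodium carbene from diazodione A5 takes the oxygen of the trans epoxide A6, the benzylic C–O bond opens and the enolate oxygen closes on C3 to give A4.
- For: the dioxane ring forms in one step, the epoxide stereocentres come from reliable asymmetric epoxidation, the symmetric dione removes the O1/O4 question, and the C6 carbon is already present. On the source of chirality it is as strong as the chosen route.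
- Against: the benzylic carbon passes through a cation-like state, so cis versus trans at C3 is not secured. Afterwards ring A must be dehydrogenated twice next to a sensitive cis benzylic ether and O-methylated, and the ester must be turned into the propenol chain in several steps.
- Comparison: the chosen route keeps ring A aromatic from the first step and has a two-step tail.

**Alternative 3:** lactone arylation and anti hydride delivery.
- Disconnection: C3–C1' and C3–H.
- Forward key step: Grignard reagent A9 adds to the carbonyl of lactone A8. The hemiketal A10 is ionised by a Lewis acid and reduced by a silane through the same type of O4=C3 oxocarbenium ion, giving A7.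
- For: the stereochemical logic is that of the chosen route, but on the precedented ground of C-aryl glycoside synthesis, and C2 comes from the chiral pool. On precedent and on the source of C2 it is stronger.
- Against: A8 is an aryl ester. Its tetrahedral adduct can expel phenoxide and take a second equivalent of A9, and its acidic C2 proton can be removed by A9. Making A8 requires the two ring A oxygens to be told apart in extra steps, and ring C needs its own halide synthesis.
- Comparison: the chosen strategy uses a one-oxygen phenol and an aldehyde, and places O4 without any regiochemical decision. Alternative 3 is kept as the fallback for the key step.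

Key step: step 10

Assumption: the sense of induction of the ruthenium carbene catalyst in step 8 cannot be predicted for this substrate; the ligand antipode that gives the 2S product is used, both antipodes being available.

## Route

Step 1
Reactants: 1 3,4-dihydroxy-5-methoxybenzaldehyde (5-hydroxyvanillin)
Product: 2 3,4-diacetoxy-5-methoxybenzaldehyde
Conditions: Ac2O, pyridine, DMAP (cat.), CH2Cl2, 0 °C to rt
Reagents that add atoms: acetic anhydride, CC(=O)OC(C)=O
Why: O-acetylation of both phenols; the acetates tolerate the Lewis acid, diazo and carbene chemistry of steps 2 to 4, where free phenols would compete.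

Step 2
Reactants: 2 3,4-diacetoxy-5-methoxybenzaldehyde; 3 ethyl diazoacetate
Product: 4 ethyl 3-(3,4-diacetoxy-5-methoxyphenyl)-3-oxopropanoate
Conditions: SnCl2 (10 mol%), CH2Cl2, rt
Reagents that add atoms: none
Why: Roskamp reaction: the diazo carbon adds to the Lewis-acid-activated aldehyde and a 1,2-hydride shift with loss of nitrogen gives the β-keto ester; the acetoxy groups make the aldehyde more electrophilic than a trialkoxy analogue.

Step 3
Reactants: 4 ethyl 3-(3,4-diacetoxy-5-methoxyphenyl)-3-oxopropanoate
Product: 5 ethyl 2-diazo-3-(3,4-diacetoxy-5-methoxyphenyl)-3-oxopropanoate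
Conditions: 4-acetamidobenzenesulfonyl azide, Et3N, MeCN, 0 °C to rt
Reagents that add atoms: 4-acetamidobenzenesulfonyl azide, CC(=O)Nc1ccc(cc1)S(=O)(=O)N=[N+]=[N-]
Why: Regitz diazo transfer to the active methylene group; the amine base is not nucleophilic enough to cleave the aryl acetates.

Step 4
Reactants: 5 ethyl 2-diazo-3-(3,4-diacetoxy-5-methoxyphenyl)-3-oxopropanoate; 6 4-chloro-2-methoxyphenol
Product: 7 ethyl 2-(4-chloro-2-methoxyphenoxy)-3-(3,4-diacetoxy-5-methoxyphenyl)-3-oxopropanoate (racemic)
Conditions: Rh2(OAc)4 (1 mol%), toluene, 80 °C, slow addition of 5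
Reagents that add atoms: none
Why: Rhodium carbene O–H insertion into the phenol forms the O1–C2 bond under neutral conditions, so no phenoxide is present to strip acetyl groups from ring C; the stereocentre formed is labile and is removed in step 5.

Step 5
Reactants: 7 ethyl 2-(4-chloro-2-methoxyphenoxy)-3-(3,4-diacetoxy-5-methoxyphenyl)-3-oxopropanoate
Product: 8 ethyl 5-chloro-3-(3,4-diacetoxy-5-methoxyphenyl)-7-methoxy-1-benzofuran-2-carboxylate
Conditions: MeSO3H, CH2Cl2, 0 °C to rt
Reagents that add atoms: none
Why: Acid-catalysed cyclodehydration (intramolecular Friedel–Crafts hydroxyalkylation, then loss of water): the protonated aryl ketone is attacked by the only free position ortho to the ether oxygen, and aromatisation to the benzofuran drives the reaction. Any acetate lost here does not matter, because step 6 removes both.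

Step 6
Reactants: 8 ethyl 5-chloro-3-(3,4-diacetoxy-5-methoxyphenyl)-7-methoxy-1-benzofuran-2-carboxylate
Product: 9 5-[5-chloro-2-(hydroxymethyl)-7-methoxy-1-benzofuran-3-yl]-3-methoxybenzene-1,2-diol
Conditions: iBu2AlH (8 equiv), CH2Cl2, −78 to 0 °C; aq. potassium sodium tartrate, then pH 3
Reagents that add atoms: none
Why: Hydride reduction of the ester to the primary alcohol; the aryl acetates are cleaved reductively in the same operation, and the aryl chloride and the benzofuran are inert at this temperature.

Step 7
Reactants: 9 5-[5-chloro-2-(hydroxymethyl)-7-methoxy-1-benzofuran-3-yl]-3-methoxybenzene-1,2-diol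
Product: 10 [5-chloro-3-(3,4-diacetoxy-5-methoxyphenyl)-7-methoxy-1-benzofuran-2-yl]methyl acetate
Conditions: Ac2O, pyridine, DMAP (cat.), CH2Cl2, rt
Reagents that add atoms: acetic anhydride, CC(=O)OC(C)=O
Why: Peracetylation: it removes the chelating catechol before the hydrogenation, makes ring C electron-poor for the key step and protects the primary alcohol.

Step 8
Reactants: 10 [5-chloro-3-(3,4-diacetoxy-5-methoxyphenyl)-7-methoxy-1-benzofuran-2-yl]methyl acetate
Product: 11 [(2S,3R)-5-chloro-3-(3,4-diacetoxy-5-methoxyphenyl)-7-methoxy-2,3-dihydro-1-benzofuran-2-yl]methyl acetate (2,3-cis)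
Conditions: [Ru(cod)(2-methylallyl)2] (5 mol%), (R,R)-SINpEt·HBF4 (10 mol%), KOtBu (12 mol%), H2 (80 bar), toluene, 40 °C
Reagents that add atoms: none
Why: Asymmetric hydrogenation of the furan ring of a benzofuran with a chiral ruthenium bis(N-heterocyclic carbene) catalyst (SINpEt is 1,3-bis[1-(naphthalen-1-yl)ethyl]imidazolin-2-ylidene): both hydrogens add to one face of C2=C3, which gives the cis product, and the ligand selects the face and so sets C2 (2S). C3 is also formed but is erased in step 9.

Step 9
Reactants: 11 [(2S,3R)-5-chloro-3-(3,4-diacetoxy-5-methoxyphenyl)-7-methoxy-2,3-dihydro-1-benzofuran-2-yl]methyl acetate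
Product: 12 [(2R,3RS)-5-chloro-3-(3,4-diacetoxy-5-methoxyphenyl)-3-hydroperoxy-7-methoxy-2,3-dihydro-1-benzofuran-2-yl]methyl acetate
Conditions: N-hydroxyphthalimide (20 mol%), AIBN (5 mol%), O2 (1 atm), MeCN, 65 °C, stopped at partial conversion
Reagents that add atoms: dioxygen, O=O
Why: N-Hydroxyphthalimide-catalysed autoxidation: the phthalimide N-oxyl radical abstracts the weakest hydrogen, the tertiary C3–H benzylic to both rings; the radical takes up oxygen and the peroxyl radical is reduced by the catalyst. C2 is not touched (its descriptor changes only because the priorities change); C3 forms as a mixture, and either epimer serves in step 10.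

Step 10
Reactants: 12 [(2R,3RS)-5-chloro-3-(3,4-diacetoxy-5-methoxyphenyl)-3-hydroperoxy-7-methoxy-2,3-dihydro-1-benzofuran-2-yl]methyl acetate
Product: 14 [(2R,3S)-6-chloro-3-(3,4-diacetoxy-5-methoxyphenyl)-8-methoxy-2,3-dihydro-1,4-benzodioxin-2-yl]methyl acetate, via oxocarbenium ion 13 (not isolated)
Conditions: Et3SiH (5 equiv), BF3·OEt2 (1.5 equiv), CH2Cl2, −78 to −40 °C
Reagents that add atoms: none
Why: Proposed new method: BF3 binds the terminal oxygen of the hydroperoxide, and as the O–O bond ionises the ring A carbon C4a shifts from C3 to the inner oxygen, so the furan ring grows by one atom into the dioxane ring (a ring expansion by 1,2-shift, not a separate cyclisation) and C3 becomes the aryl-stabilised oxocarbenium ion 13. The closest known reaction type is the acid-promoted Hock (Criegee) rearrangement of tertiary benzylic hydroperoxides, including its interrupted forms in which the oxocarbenium ion is trapped, combined here with the ionic hydrogenation known from lactol reduction. Of the three groups on C3, C4a should migrate: its ortho oxygen O1 raises its aptitude, ring C is deactivated by two acetoxy groups, and C2, although it bears oxygen, is damped by the β-acetoxy group and by conjugation of O1 with ring A. Breaking the O–O rather than the C3–O bond is favoured by complexation at the unhindered terminal oxygen and by the low temperature; the C3 cation from C–O ionisation would be reduced by the silane to 11 or its C3 epimer, which can be oxidised again. The new stereocentre C3 is set by C2: A(1,2) strain with the C3 aryl group holds the acetoxymethyl group pseudo-axial in 13, and hydride from Et3SiH enters on the opposite face, giving the 2,3-cis product under kinetic control. The excess of silane is there so that reduction outruns loss of the C2 proton, which would lead through an achiral benzodioxine and erase C2.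

Step 11
Reactants: 14 [(2R,3S)-6-chloro-3-(3,4-diacetoxy-5-methoxyphenyl)-8-methoxy-2,3-dihydro-1,4-benzodioxin-2-yl]methyl acetate; 15 methyl acrylate
Product: 16 methyl (E)-3-[(2R,3S)-2-(acetoxymethyl)-3-(3,4-diacetoxy-5-methoxyphenyl)-8-methoxy-2,3-dihydro-1,4-benzodioxin-6-yl]prop-2-enoate
Conditions: Pd2(dba)3 (2.5 mol%), P(tBu)3 (10 mol%), Cy2NMe (1.5 equiv), 1,4-dioxane, 100 °C
Reagents that add atoms: none
Why: Mizoroki–Heck reaction: the bulky electron-rich phosphine allows oxidative addition to the unhindered aryl chloride, and insertion with β-hydride elimination gives the (E)-cinnamate. The hindered amine is the only base, so the acetates stay on and no phenoxide exists at high temperature to open the C3–O4 bond.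

Step 12
Reactants: 16 methyl (E)-3-[(2R,3S)-2-(acetoxymethyl)-3-(3,4-diacetoxy-5-methoxyphenyl)-8-methoxy-2,3-dihydro-1,4-benzodioxin-6-yl]prop-2-enoate
Product: 17 (E)-3-[(2R,3S)-3-(3,4-dihydroxy-5-methoxyphenyl)-2-(hydroxymethyl)-8-methoxy-2,3-dihydro-1,4-benzodioxin-6-yl]prop-2-en-1-ol (target)
Conditions: iBu2AlH (12 equiv), CH2Cl2, −78 to −30 °C; aq. potassium sodium tartrate, pH 5 to 6, under argon
Reagents that add atoms: none
Why: Hydride reduction: 1,2-reduction of the cinnamate to the (E)-allylic alcohol and reductive cleavage of the three acetates in one operation, the usual way from acetylated cinnamates to coniferyl-type alcohols. The phenols are set free as aluminium aryloxides at low temperature and then by a mildly acidic work-up, so the cis configuration is not exposed to base.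

## Compound list

1 | 3,4-dihydroxy-5-methoxybenzaldehyde (5-hydroxyvanillin) | COc1cc(C=O)cc(O)c1O | starting material
2 | 3,4-diacetoxy-5-methoxybenzaldehyde | COc1cc(C=O)cc(OC(C)=O)c1OC(C)=O | intermediate
3 | ethyl diazoacetate | CCOC(=O)C=[N+]=[N-] | starting material
4 | ethyl 3-(3,4-diacetoxy-5-methoxyphenyl)-3-oxopropanoate | CCOC(=O)CC(=O)c1cc(OC)c(OC(C)=O)c(OC(C)=O)c1 | intermediate
5 | ethyl 2-diazo-3-(3,4-diacetoxy-5-methoxyphenyl)-3-oxopropanoate | CCOC(=O)C(=[N+]=[N-])C(=O)c1cc(OC)c(OC(C)=O)c(OC(C)=O)c1 | intermediate
6 | 4-chloro-2-methoxyphenol (4-chloroguaiacol) | COc1cc(Cl)ccc1O | starting material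
7 | ethyl 2-(4-chloro-2-methoxyphenoxy)-3-(3,4-diacetoxy-5-methoxyphenyl)-3-oxopropanoate (racemic) | CCOC(=O)C(Oc1ccc(Cl)cc1OC)C(=O)c1cc(OC)c(OC(C)=O)c(OC(C)=O)c1 | intermediate
8 | ethyl 5-chloro-3-(3,4-diacetoxy-5-methoxyphenyl)-7-methoxy-1-benzofuran-2-carboxylate | CCOC(=O)c1oc2c(OC)cc(Cl)cc2c1-c1cc(OC)c(OC(C)=O)c(OC(C)=O)c1 | intermediate
9 | 5-[5-chloro-2-(hydroxymethyl)-7-methoxy-1-benzofuran-3-yl]-3-methoxybenzene-1,2-diol | COc1cc(-c2c(CO)oc3c(OC)cc(Cl)cc23)cc(O)c1O | intermediate
10 | [5-chloro-3-(3,4-diacetoxy-5-methoxyphenyl)-7-methoxy-1-benzofuran-2-yl]methyl acetate | COc1cc(-c2c(COC(C)=O)oc3c(OC)cc(Cl)cc23)cc(OC(C)=O)c1OC(C)=O | intermediate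
11 | [(2S,3R)-5-chloro-3-(3,4-diacetoxy-5-methoxyphenyl)-7-methoxy-2,3-dihydro-1-benzofuran-2-yl]methyl acetate (2,3-cis) | COc1cc([C@@H]2c3cc(Cl)cc(OC)c3O[C@@H]2COC(C)=O)cc(OC(C)=O)c1OC(C)=O | intermediate
12 | [(2R,3RS)-5-chloro-3-(3,4-diacetoxy-5-methoxyphenyl)-3-hydroperoxy-7-methoxy-2,3-dihydro-1-benzofuran-2-yl]methyl acetate | COc1cc(C2(OO)c3cc(Cl)cc(OC)c3O[C@@H]2COC(C)=O)cc(OC(C)=O)c1OC(C)=O | intermediate
13 | (2R)-2-(acetoxymethyl)-6-chloro-3-(3,4-diacetoxy-5-methoxyphenyl)-8-methoxy-2H-1,4-benzodioxin-4-ium (oxocarbenium ion) | COc1cc(C2=[O+]c3cc(Cl)cc(OC)c3O[C@@H]2COC(C)=O)cc(OC(C)=O)c1OC(C)=O | intermediate (not isolated)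
14 | [(2R,3S)-6-chloro-3-(3,4-diacetoxy-5-methoxyphenyl)-8-methoxy-2,3-dihydro-1,4-benzodioxin-2-yl]methyl acetate (2,3-cis) | COc1cc([C@@H]2Oc3cc(Cl)cc(OC)c3O[C@@H]2COC(C)=O)cc(OC(C)=O)c1OC(C)=O | intermediate
15 | methyl acrylate | C=CC(=O)OC | starting material
16 | methyl (E)-3-[(2R,3S)-2-(acetoxymethyl)-3-(3,4-diacetoxy-5-methoxyphenyl)-8-methoxy-2,3-dihydro-1,4-benzodioxin-6-yl]prop-2-enoate | COc1cc([C@@H]2Oc3cc(/C=C/C(=O)OC)cc(OC)c3O[C@@H]2COC(C)=O)cc(OC(C)=O)c1OC(C)=O | intermediate
17 | (E)-3-[(2R,3S)-3-(3,4-dihydroxy-5-methoxyphenyl)-2-(hydroxymethyl)-8-methoxy-2,3-dihydro-1,4-benzodioxin-6-yl]prop-2-en-1-ol | COc1cc([C@@H]2Oc3cc(/C=C/CO)cc(OC)c3O[C@@H]2CO)cc(O)c1O | target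

## Step count and least certain steps

Total: 12 steps. Longest linear sequence: 12 steps, from 1 to 17; compounds 3, 6 and 15 are bought.

**Step 10 (key step, proposed new method).** Several things can go wrong.
- Migration of the wrong group: ring C would give a ring-opened aryl ester, C2 a 1,3-benzodioxine acetal.
- Ionisation of the C3–O bond with loss of hydrogen peroxide and aromatisation to the benzofuran, which also destroys C2.
- Proton loss from 13 before hydride capture, which erodes the enantiomeric purity.
- Hydride delivery syn to the acetoxymethyl group, which gives the trans isomer.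

These risks come from the fact that the rearrangement has not been run on a dihydrobenzofuran, where the migrating and the competing groups are close in aptitude.

Fallback, known chemistry only; it sets out from 6 and comes back at 14, and reaches the same type of cation from a hemiketal. Phenol 6 is ortho-formylated (MgCl2, Et3N, paraformaldehyde) to 5-chloro-2-hydroxy-3-methoxybenzaldehyde F1. Methyl (S)-glycerate is silylated at the primary hydroxyl (TBSCl, imidazole) to methyl (2S)-3-[(tert-butyldimethylsilyl)oxy]-2-hydroxypropanoate F2. A Mitsunobu reaction of F1 with F2 (PPh3, diisopropyl azodicarboxylate) gives, with inversion, the aryl ether methyl (2R)-3-[(tert-butyldimethylsilyl)oxy]-2-(4-chloro-2-formyl-6-methoxyphenoxy)propanoate F3. Dakin oxidation (mCPBA, then Et3N in MeOH) turns the formyl group into the O4 phenol, which lactonises (pyridinium p-toluenesulfonate, toluene, 80 °C) to (3R)-3-{[(tert-butyldimethylsilyl)oxy]methyl}-7-chloro-5-methoxy-1,4-benzodioxin-2(3H)-one F4. For ring C, Dakin oxidation of commercial 5-bromo-2-hydroxy-3-methoxybenzaldehyde gives 5-bromo-3-methoxybenzene-1,2-diol F5, which is silylated to 5-bromo-1,2-bis[(tert-butyldimethylsilyl)oxy]-3-methoxybenzene F6. Bromine–lithium exchange on F6 (nBuLi, −78 °C) and addition of the aryllithium to F4 (lactone kept in excess, −78 °C) give the hemiketal (2R,3RS)-3-{3,4-bis[(tert-butyldimethylsilyl)oxy]-5-methoxyphenyl}-2-{[(tert-butyldimethylsilyl)oxy]methyl}-6-chloro-8-methoxy-2,3-dihydro-1,4-benzodioxin-3-ol F7. Without purification F7 is reduced with BF3·OEt2 and Et3SiH, as in C-aryl glycoside synthesis, to the cis compound (2R,3S)-3-{3,4-bis[(tert-butyldimethylsilyl)oxy]-5-methoxyphenyl}-2-{[(tert-butyldimethylsilyl)oxy]methyl}-6-chloro-8-methoxy-2,3-dihydro-1,4-benzodioxine F8. HF·pyridine removes the silyl groups to give [(2R,3S)-6-chloro-3-(3,4-dihydroxy-5-methoxyphenyl)-8-methoxy-2,3-dihydro-1,4-benzodioxin-2-yl]methanol F9, and Ac2O in pyridine returns 14.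

**Step 9.** Most likely to go wrong: radical-induced decomposition of the hydroperoxide once it accumulates (the alkoxyl radical would cleave the C2–C3 bond), and hydrogen abstraction at C2 or at a methoxy group because the tertiary C3–H is shielded by two aryl groups.

Fallback, from 11, coming back at 14: Kharasch–Sosnovsky peroxidation (tBuOOH, CuCl cat., MeCN, 60 °C) gives the mixed peroxide [(2R,3RS)-3-(tert-butylperoxy)-5-chloro-3-(3,4-diacetoxy-5-methoxyphenyl)-7-methoxy-2,3-dihydro-1-benzofuran-2-yl]methyl acetate F10. It does not propagate chain decomposition, and it is submitted to the Lewis acid and silane of step 10 with tert-butoxide as the leaving group, which gives 14.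

**Step 8.** Most likely to go wrong:
- low conversion, because the furan double bond is tetrasubstituted and flanked by an aryl group;
- hydrogenolysis of the furfuryl-type C–O bond or of the C–Cl bond;
- poor facial selectivity, since the catalyst class is proven mainly for 2-substituted benzofurans.

Fallback, from 8, coming back at 12: magnesium in methanol reduces the conjugated ester (with transesterification and loss of the aryl acetates) to the racemic trans ester methyl (2RS,3RS)-5-chloro-3-(3,4-dihydroxy-5-methoxyphenyl)-7-methoxy-2,3-dihydro-1-benzofuran-2-carboxylate F11. Separation on a chiral stationary phase gives methyl (2S,3S)-5-chloro-3-(3,4-dihydroxy-5-methoxyphenyl)-7-methoxy-2,3-dihydro-1-benzofuran-2-carboxylate F12. iBu2AlH reduction gives 5-[(2S,3S)-5-chloro-2-(hydroxymethyl)-7-methoxy-2,3-dihydro-1-benzofuran-3-yl]-3-methoxybenzene-1,2-diol F13, and acetylation gives [(2S,3S)-5-chloro-3-(3,4-diacetoxy-5-methoxyphenyl)-7-methoxy-2,3-dihydro-1-benzofuran-2-yl]methyl acetate F14. F14 is the C3 epimer of 11 with the same C2 configuration, and the autoxidation of step 9 converts it into 12.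

**Step 11.** Most likely to go wrong: slow oxidative addition to the electron-rich aryl chloride, so that prolonged heating leads to acetate loss and then to opening of the C3–O4 bond, or to acrylate polymerisation.

Fallback, from 14, coming back at 17: Suzuki–Miyaura coupling with (E)-3-(4,4,5,5-tetramethyl-1,3,2-dioxaborolan-2-yl)prop-2-en-1-ol (Pd(OAc)2, SPhos, anhydrous K3PO4, 1,4-dioxane, 70 °C) gives [(2R,3S)-3-(3,4-diacetoxy-5-methoxyphenyl)-6-[(E)-3-hydroxyprop-1-en-1-yl]-8-methoxy-2,3-dihydro-1,4-benzodioxin-2-yl]methyl acetate F15. Its three acetates are removed with iBu2AlH as in step 12 to give 17.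

## Further compounds

F1 | step 10 | 5-chloro-2-hydroxy-3-methoxybenzaldehyde | COc1cc(Cl)cc(C=O)c1O
F2 | step 10 | methyl (2S)-3-[(tert-butyldimethylsilyl)oxy]-2-hydroxypropanoate | COC(=O)[C@@H](O)CO[Si](C)(C)C(C)(C)C
F3 | step 10 | methyl (2R)-3-[(tert-butyldimethylsilyl)oxy]-2-(4-chloro-2-formyl-6-methoxyphenoxy)propanoate | COC(=O)[C@@H](CO[Si](C)(C)C(C)(C)C)Oc1c(C=O)cc(Cl)cc1OC
F4 | step 10 | (3R)-3-{[(tert-butyldimethylsilyl)oxy]methyl}-7-chloro-5-methoxy-1,4-benzodioxin-2(3H)-one | O=C1Oc2cc(Cl)cc(OC)c2O[C@@H]1CO[Si](C)(C)C(C)(C)C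
F5 | step 10 | 5-bromo-3-methoxybenzene-1,2-diol | COc1cc(Br)cc(O)c1O
F6 | step 10 | 5-bromo-1,2-bis[(tert-butyldimethylsilyl)oxy]-3-methoxybenzene | COc1cc(Br)cc(O[Si](C)(C)C(C)(C)C)c1O[Si](C)(C)C(C)(C)C
F7 | step 10 | (2R,3RS)-3-{3,4-bis[(tert-butyldimethylsilyl)oxy]-5-methoxyphenyl}-2-{[(tert-butyldimethylsilyl)oxy]methyl}-6-chloro-8-methoxy-2,3-dihydro-1,4-benzodioxin-3-ol | COc1cc(C2(O)Oc3cc(Cl)cc(OC)c3O[C@@H]2CO[Si](C)(C)C(C)(C)C)cc(O[Si](C)(C)C(C)(C)C)c1O[Si](C)(C)C(C)(C)C
F8 | step 10 | (2R,3S)-3-{3,4-bis[(tert-butyldimethylsilyl)oxy]-5-methoxyphenyl}-2-{[(tert-butyldimethylsilyl)oxy]methyl}-6-chloro-8-methoxy-2,3-dihydro-1,4-benzodioxine | COc1cc([C@@H]2Oc3cc(Cl)cc(OC)c3O[C@@H]2CO[Si](C)(C)C(C)(C)C)cc(O[Si](C)(C)C(C)(C)C)c1O[Si](C)(C)C(C)(C)C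
F9 | step 10 | [(2R,3S)-6-chloro-3-(3,4-dihydroxy-5-methoxyphenyl)-8-methoxy-2,3-dihydro-1,4-benzodioxin-2-yl]methanol | COc1cc([C@@H]2Oc3cc(Cl)cc(OC)c3O[C@@H]2CO)cc(O)c1O
F10 | step 9 | [(2R,3RS)-3-(tert-butylperoxy)-5-chloro-3-(3,4-diacetoxy-5-methoxyphenyl)-7-methoxy-2,3-dihydro-1-benzofuran-2-yl]methyl acetate | COc1cc(C2(OOC(C)(C)C)c3cc(Cl)cc(OC)c3O[C@@H]2COC(C)=O)cc(OC(C)=O)c1OC(C)=O
F11 | step 8 | methyl (2RS,3RS)-5-chloro-3-(3,4-dihydroxy-5-methoxyphenyl)-7-methoxy-2,3-dihydro-1-benzofuran-2-carboxylate (racemic trans) | COc1cc([C@H]2c3cc(Cl)cc(OC)c3O[C@@H]2C(=O)OC)cc(O)c1O.COc1cc([C@@H]2c3cc(Cl)cc(OC)c3O[C@H]2C(=O)OC)cc(O)c1O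
F12 | step 8 | methyl (2S,3S)-5-chloro-3-(3,4-dihydroxy-5-methoxyphenyl)-7-methoxy-2,3-dihydro-1-benzofuran-2-carboxylate | COc1cc([C@H]2c3cc(Cl)cc(OC)c3O[C@@H]2C(=O)OC)cc(O)c1O
F13 | step 8 | 5-[(2S,3S)-5-chloro-2-(hydroxymethyl)-7-methoxy-2,3-dihydro-1-benzofuran-3-yl]-3-methoxybenzene-1,2-diol | COc1cc([C@H]2c3cc(Cl)cc(OC)c3O[C@@H]2CO)cc(O)c1O
F14 | step 8 | [(2S,3S)-5-chloro-3-(3,4-diacetoxy-5-methoxyphenyl)-7-methoxy-2,3-dihydro-1-benzofuran-2-yl]methyl acetate | COc1cc([C@H]2c3cc(Cl)cc(OC)c3O[C@@H]2COC(C)=O)cc(OC(C)=O)c1OC(C)=O
F15 | step 11 | [(2R,3S)-3-(3,4-diacetoxy-5-methoxyphenyl)-6-[(E)-3-hydroxyprop-1-en-1-yl]-8-methoxy-2,3-dihydro-1,4-benzodioxin-2-yl]methyl acetate | COc1cc([C@@H]2Oc3cc(/C=C/CO)cc(OC)c3O[C@@H]2COC(C)=O)cc(OC(C)=O)c1OC(C)=O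
A1 | alternative 1 | ethyl (2S,3S)-2-(4-bromo-2-iodo-6-methoxyphenoxy)-3-{3,4-bis[(tert-butyldimethylsilyl)oxy]-5-methoxyphenyl}-3-hydroxypropanoate | COc1cc([C@H](O)[C@H](Oc2c(I)cc(Br)cc2OC)C(=O)OCC)cc(O[Si](C)(C)C(C)(C)C)c1O[Si](C)(C)C(C)(C)C
A2 | alternative 1 | 4-bromo-2-iodo-6-methoxyphenol | COc1cc(Br)cc(I)c1O
A3 | alternative 1 | 3,4-bis[(tert-butyldimethylsilyl)oxy]-5-methoxybenzaldehyde | COc1cc(C=O)cc(O[Si](C)(C)C(C)(C)C)c1O[Si](C)(C)C(C)(C)C
A4 | alternative 2 | methyl (2R,3S)-3-{3,4-bis[(tert-butyldimethylsilyl)oxy]-5-methoxyphenyl}-2-{[(tert-butyldimethylsilyl)oxy]methyl}-8-oxo-2,3,5,6,7,8-hexahydro-1,4-benzodioxine-6-carboxylate (C6 epimers) | COc1cc([C@@H]2OC3=C(O[C@@H]2CO[Si](C)(C)C(C)(C)C)C(=O)CC(C(=O)OC)C3)cc(O[Si](C)(C)C(C)(C)C)c1O[Si](C)(C)C(C)(C)C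
A5 | alternative 2 | methyl 4-diazo-3,5-dioxocyclohexane-1-carboxylate | COC(=O)C1CC(=O)C(=[N+]=[N-])C(=O)C1
A6 | alternative 2 | (2R,3R)-2-{[(tert-butyldimethylsilyl)oxy]methyl}-3-{3,4-bis[(tert-butyldimethylsilyl)oxy]-5-methoxyphenyl}oxirane (trans) | COc1cc([C@H]2O[C@@H]2CO[Si](C)(C)C(C)(C)C)cc(O[Si](C)(C)C(C)(C)C)c1O[Si](C)(C)C(C)(C)C
A7 | alternative 3 | (2R,3S)-3-{3,4-bis[(tert-butyldimethylsilyl)oxy]-5-methoxyphenyl}-6-bromo-8-methoxy-2-{[(tert-butyldimethylsilyl)oxy]methyl}-2,3-dihydro-1,4-benzodioxine | COc1cc([C@@H]2Oc3cc(Br)cc(OC)c3O[C@@H]2CO[Si](C)(C)C(C)(C)C)cc(O[Si](C)(C)C(C)(C)C)c1O[Si](C)(C)C(C)(C)C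
A8 | alternative 3 | (3R)-7-bromo-3-{[(tert-butyldimethylsilyl)oxy]methyl}-5-methoxy-1,4-benzodioxin-2(3H)-one | O=C1Oc2cc(Br)cc(OC)c2O[C@@H]1CO[Si](C)(C)C(C)(C)C
A9 | alternative 3 | {3,4-bis[(tert-butyldimethylsilyl)oxy]-5-methoxyphenyl}magnesium bromide | COc1cc([Mg]Br)cc(O[Si](C)(C)C(C)(C)C)c1O[Si](C)(C)C(C)(C)C
A10 | alternative 3 | (2R,3RS)-3-{3,4-bis[(tert-butyldimethylsilyl)oxy]-5-methoxyphenyl}-6-bromo-2-{[(tert-butyldimethylsilyl)oxy]methyl}-8-methoxy-2,3-dihydro-1,4-benzodioxin-3-ol | COc1cc(C2(O)Oc3cc(Br)cc(OC)c3O[C@@H]2CO[Si](C)(C)C(C)(C)C)cc(O[Si](C)(C)C(C)(C)C)c1O[Si](C)(C)C(C)(C)C
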